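**Plan**

- Retrosynthesis: (a) remove the three silyl ethers; (b) take the C8 prenyl group back to allyl (cross-metathesis); (c) cut ring C at C2–C3 and at C4–C4a, which leaves an O-aryl oxocarbenium ion (ring A–O1=C2–ring B) and ethoxyethyne as the C3–C4 unit with the ketone masked as its enol ether; (d) cut C2–O1 of the mixed acetal to a ring A phenol and a ring B benzaldehyde acetal.
- Enabling feature: O1 sits on the phloroglucinol-type ring A and C2 is benzylic to ring B, which carries an ortho oxygen. Ionisation at C2 therefore gives a stabilised cationic 2-oxadiene C4a=C8a–O1=C2. C4a is ortho to O1, ortho to the C5 oxygen, para to the C7 oxygen and the only free ortho carbon, so it closes onto C4.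
- Forward order: ring A phenol (silylation, O-allylation, Claisen); ring B acetal (silylation, acetalisation, α-arylation, Wittig); union through C2–O1 as a mixed acetal; ring C closes in one operation with both C–C bonds; then prenyl, then desilylation.
- Stereochemistry: the only stereocentre, C2 (S), is set in the annulation by a chiral counteranion and afterwards meets only neutral or buffered conditions.
- The C8 prenyl group is carried as allyl through the cationic step, because a prenyl group ortho to O1 would capture the oxocarbenium ion in a six-membered ene closure.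

Key step: step 9

Assumption: the sense of induction of the chiral acid in step 9 has no direct precedent; the enantiomer to be used is the one that leads to the (2S) product.

**Route**

Step 1
Reactants: 1 phloroglucinol
Product: 2 3,5-bis(tert-butyldimethylsilyloxy)phenol
Conditions: TBSCl (2.0 equiv), imidazole, DMF, 0 °C → rt
Reagents that add atoms: tert-butyldimethylsilyl chloride, CC(C)(C)[Si](C)(C)Cl
Why: Silylation of phenols with a silyl chloride and imidazole; the three hydroxyls of 1 are equivalent, so the bis-silyl ether is a single constitutional isomer, to be separated from the mono- and tris-silyl ethers, which are returned to the step.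

Step 2
Reactants: 2 3,5-bis(tert-butyldimethylsilyloxy)phenol; 3 allyl alcohol
Product: 4 1-(allyloxy)-3,5-bis(tert-butyldimethylsilyloxy)benzene
Conditions: PPh3, DIAD, THF, 0 °C → rt
Reagents that add atoms: none
Why: Mitsunobu etherification of a phenol with a primary allylic alcohol runs under neutral conditions and so avoids a free phenoxide that could scramble the aryl silyl ethers.

Step 3
Reactants: 4 1-(allyloxy)-3,5-bis(tert-butyldimethylsilyloxy)benzene
Product: 5 2-allyl-3,5-bis(tert-butyldimethylsilyloxy)phenol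
Conditions: PhNEt2, 190 °C (sealed tube)
Reagents that add atoms: none
Why: Aromatic Claisen rearrangement ([3,3]-sigmatropic shift, then tautomerisation) delivers the allyl group to an ortho carbon, and the two ortho positions of 4 are equivalent, so one regioisomer should form.

Step 4
Reactants: 6 5-bromo-2-hydroxybenzaldehyde
Product: 7 5-bromo-2-(triisopropylsilyloxy)benzaldehyde
Conditions: TIPSCl, imidazole, DMF, rt
Reagents that add atoms: triisopropylsilyl chloride, CC(C)[Si](Cl)(C(C)C)C(C)C
Why: Silylation of the phenol; the triisopropylsilyl ether is chosen because it should withstand the carbonate base of step 6 and the acids of steps 8 and 9.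

Step 5
Reactants: 7 5-bromo-2-(triisopropylsilyloxy)benzaldehyde
Product: 8 [4-bromo-2-(dimethoxymethyl)phenoxy]triisopropylsilane
Conditions: HC(OMe)3, PPTS (cat.), MeOH, rt
Reagents that add atoms: trimethyl orthoformate, COC(OC)OC
Why: Acid-catalysed acetalisation with an orthoformate masks the aldehyde for steps 6 and 7 and supplies the dimethyl acetal needed in step 8.

Step 6
Reactants: 8 [4-bromo-2-(dimethoxymethyl)phenoxy]triisopropylsilane; 9 isobutyraldehyde
Product: 10 2-[3-(dimethoxymethyl)-4-(triisopropylsilyloxy)phenyl]-2-methylpropanal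
Conditions: [Pd(C3H5)Cl]2 (1 mol %), 1,1'-bis(diphenylphosphino)ferrocene, Cs2CO3, 1,4-dioxane, 80 °C
Reagents that add atoms: none
Why: Palladium-catalysed α-arylation of the enolate of an α-branched aldehyde builds the quaternary benzylic carbon, and the product cannot enolise, so a second arylation is excluded.

Step 7
Reactants: 10 2-[3-(dimethoxymethyl)-4-(triisopropylsilyloxy)phenyl]-2-methylpropanal
Product: 11 [2-(dimethoxymethyl)-4-(2-methylbut-3-en-2-yl)phenoxy]triisopropylsilane
Conditions: Ph3PCH3Br, KOt-Bu, THF, 0 °C → rt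
Reagents that add atoms: methyltriphenylphosphonium bromide, C[P+](c1ccccc1)(c1ccccc1)c1ccccc1.[Br-]
Why: Wittig methylenation of the non-enolisable aldehyde completes the 2-methylbut-3-en-2-yl group.

Step 8
Reactants: 11 [2-(dimethoxymethyl)-4-(2-methylbut-3-en-2-yl)phenoxy]triisopropylsilane; 5 2-allyl-3,5-bis(tert-butyldimethylsilyloxy)phenol
Product: 13 {2-[(2-allyl-3,5-bis(tert-butyldimethylsilyloxy)phenoxy)(methoxy)methyl]-4-(2-methylbut-3-en-2-yl)phenoxy}triisopropylsilane (racemic at the acetal carbon), via α-chloro ether 12 (not isolated)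
Conditions: AcCl, ZnBr2 (cat.), toluene, 0 °C → rt; then 5, i-Pr2NEt, 0 °C → rt
Reagents that add atoms: none
Why: Zinc-bromide-catalysed exchange of one methoxy group for chloride by acetyl chloride gives the α-chloro ether, which should O-alkylate the amine-buffered phenol as chloromethyl methyl ether does in a MOM protection (Williamson-type alkylation with an α-halo ether).

Step 9
Reactants: 13 {2-[(2-allyl-3,5-bis(tert-butyldimethylsilyloxy)phenoxy)(methoxy)methyl]-4-(2-methylbut-3-en-2-yl)phenoxy}triisopropylsilane; 14 ethoxyethyne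
Product: 16 (2S)-8-allyl-5,7-bis(tert-butyldimethylsilyloxy)-2-[5-(2-methylbut-3-en-2-yl)-2-(triisopropylsilyloxy)phenyl]chroman-4-one, via 4-ethoxy-2H-chromene 15 (not isolated)
Conditions: ethoxyethyne (2 equiv), 3,3'-bis(2,4,6-triisopropylphenyl)-1,1'-binaphthalene-2,2'-diyl N-triflylphosphoramide (10 mol %, the enantiomer that delivers the (2S)-chromene), 5 Å MS, toluene, –60 °C; then 1 M HCl, THF, 0 °C
Reagents that add atoms: water, O
Why: Proposed new method: the chiral acid ionises 13 by loss of methanol (taken up by the sieves) to the O-aryl oxocarbenium ion paired with the chiral phosphoramidate; the terminal carbon of ethoxyethyne adds to C2 (C2–C3 bond), the resulting 1-ethoxyvinyl cation (ketene oxonium ion) is captured by the ring A carbon ortho to O1 (C4–C4a bond), and loss of the arenium proton returns the acid and gives enol ether 15, which dilute acid hydrolyses to ketone 16. The closest known reaction types are the racemic Lewis-acid oxa-Povarov formal [4+2] of aryl acetals with alkenes, additions of ynol ethers to acetal-derived oxocarbenium ions, Friedel–Crafts closures of ketene oxonium and keteniminium ions onto arenes, and chiral phosphoric acid or phosphoramide catalysis of the aza-Povarov reaction and of benzylic cation ion pairs. The pyran ring closes stepwise as a cationic [4+2] in which C4a=C8a–O1=C2 is the four-atom partner; the second bond forms in a six-membered Friedel–Crafts closure, exo to the C4=O bond of the linear cation (6-exo-dig), which leaves C3=C4 in the ring. The C2 stereocentre is set in the first bond formation by the chiral counteranion, which should shield one face of the planar oxocarbenium ion. The step needs ionisation by loss of methoxide and not of aryloxide (the methoxy oxygen is the more basic one), capture of the vinyl cation by ring A and not by methanol (the closure is intramolecular, and C4a is ortho and para to two silyloxy groups and is the only free ortho carbon, which also fixes the regiochemistry), and no closure by the C8 allyl group (which would need a seven-membered ring or a primary cation).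

Step 10
Reactants: 16 (2S)-8-allyl-5,7-bis(tert-butyldimethylsilyloxy)-2-[5-(2-methylbut-3-en-2-yl)-2-(triisopropylsilyloxy)phenyl]chroman-4-one; 17 2-methylbut-2-ene
Product: 18 (2S)-5,7-bis(tert-butyldimethylsilyloxy)-2-[5-(2-methylbut-3-en-2-yl)-2-(triisopropylsilyloxy)phenyl]-8-(3-methylbut-2-en-1-yl)chroman-4-one
Conditions: 2-methylbut-2-ene (excess), second-generation Grubbs catalyst [RuCl2(=CHPh)(H2IMes)(PCy3)] (5 mol %), CH2Cl2, 40 °C
Reagents that add atoms: none
Why: Olefin cross-metathesis with 2-methylbut-2-ene converts the allyl group into the prenyl group, while the vinyl group on ring B, shielded by its quaternary allylic carbon, should react far more slowly.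

Step 11
Reactants: 18 (2S)-5,7-bis(tert-butyldimethylsilyloxy)-2-[5-(2-methylbut-3-en-2-yl)-2-(triisopropylsilyloxy)phenyl]-8-(3-methylbut-2-en-1-yl)chroman-4-one
Product: 19 (2S)-5,7-dihydroxy-2-[2-hydroxy-5-(2-methylbut-3-en-2-yl)phenyl]-8-(3-methylbut-2-en-1-yl)chroman-4-one
Conditions: TBAF, AcOH, THF, 0 °C
Reagents that add atoms: none
Why: Fluoride-mediated desilylation cleaves the three aryl silyl ethers, and the acetic acid buffer keeps the phenols protonated, so that base-induced ring opening to the chalcone, which would racemise C2, should not occur.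

**Compound list**

1 | phloroglucinol (benzene-1,3,5-triol) | Oc1cc(O)cc(O)c1 | starting material
2 | 3,5-bis(tert-butyldimethylsilyloxy)phenol | Oc1cc(O[Si](C)(C)C(C)(C)C)cc(O[Si](C)(C)C(C)(C)C)c1 | intermediate
3 | allyl alcohol (prop-2-en-1-ol) | C=CCO | starting material
4 | 1-(allyloxy)-3,5-bis(tert-butyldimethylsilyloxy)benzene | C=CCOc1cc(O[Si](C)(C)C(C)(C)C)cc(O[Si](C)(C)C(C)(C)C)c1 | intermediate
5 | 2-allyl-3,5-bis(tert-butyldimethylsilyloxy)phenol | C=CCc1c(O)cc(O[Si](C)(C)C(C)(C)C)cc1O[Si](C)(C)C(C)(C)C | intermediate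
6 | 5-bromo-2-hydroxybenzaldehyde | O=Cc1cc(Br)ccc1O | starting material
7 | 5-bromo-2-(triisopropylsilyloxy)benzaldehyde | O=Cc1cc(Br)ccc1O[Si](C(C)C)(C(C)C)C(C)C | intermediate
8 | [4-bromo-2-(dimethoxymethyl)phenoxy]triisopropylsilane | COC(OC)c1cc(Br)ccc1O[Si](C(C)C)(C(C)C)C(C)C | intermediate
9 | isobutyraldehyde (2-methylpropanal) | CC(C)C=O | starting material
10 | 2-[3-(dimethoxymethyl)-4-(triisopropylsilyloxy)phenyl]-2-methylpropanal | COC(OC)c1cc(C(C)(C)C=O)ccc1O[Si](C(C)C)(C(C)C)C(C)C | intermediate
11 | [2-(dimethoxymethyl)-4-(2-methylbut-3-en-2-yl)phenoxy]triisopropylsilane | COC(OC)c1cc(C(C)(C)C=C)ccc1O[Si](C(C)C)(C(C)C)C(C)C | intermediate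
12 | {2-[chloro(methoxy)methyl]-4-(2-methylbut-3-en-2-yl)phenoxy}triisopropylsilane (racemic, formed in the flask) | COC(Cl)c1cc(C(C)(C)C=C)ccc1O[Si](C(C)C)(C(C)C)C(C)C | intermediate
13 | {2-[(2-allyl-3,5-bis(tert-butyldimethylsilyloxy)phenoxy)(methoxy)methyl]-4-(2-methylbut-3-en-2-yl)phenoxy}triisopropylsilane (racemic at the acetal carbon) | COC(Oc1cc(O[Si](C)(C)C(C)(C)C)cc(O[Si](C)(C)C(C)(C)C)c1CC=C)c1cc(C(C)(C)C=C)ccc1O[Si](C(C)C)(C(C)C)C(C)C | intermediate
14 | ethoxyethyne (ethoxyacetylene) | C#COCC | starting material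
15 | (2S)-8-allyl-5,7-bis(tert-butyldimethylsilyloxy)-4-ethoxy-2-[5-(2-methylbut-3-en-2-yl)-2-(triisopropylsilyloxy)phenyl]-2H-chromene (formed in the flask) | C=CC(C)(C)c1ccc(O[Si](C(C)C)(C(C)C)C(C)C)c([C@@H]2C=C(OCC)c3c(O[Si](C)(C)C(C)(C)C)cc(O[Si](C)(C)C(C)(C)C)c(CC=C)c3O2)c1 | intermediate
16 | (2S)-8-allyl-5,7-bis(tert-butyldimethylsilyloxy)-2-[5-(2-methylbut-3-en-2-yl)-2-(triisopropylsilyloxy)phenyl]chroman-4-one | C=CC(C)(C)c1ccc(O[Si](C(C)C)(C(C)C)C(C)C)c([C@@H]2CC(=O)c3c(O[Si](C)(C)C(C)(C)C)cc(O[Si](C)(C)C(C)(C)C)c(CC=C)c3O2)c1 | intermediate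
17 | 2-methylbut-2-ene | CC=C(C)C | starting material
18 | (2S)-5,7-bis(tert-butyldimethylsilyloxy)-2-[5-(2-methylbut-3-en-2-yl)-2-(triisopropylsilyloxy)phenyl]-8-(3-methylbut-2-en-1-yl)chroman-4-one | C=CC(C)(C)c1ccc(O[Si](C(C)C)(C(C)C)C(C)C)c([C@@H]2CC(=O)c3c(O[Si](C)(C)C(C)(C)C)cc(O[Si](C)(C)C(C)(C)C)c(CC=C(C)C)c3O2)c1 | intermediate
19 | (2S)-5,7-dihydroxy-2-[2-hydroxy-5-(2-methylbut-3-en-2-yl)phenyl]-8-(3-methylbut-2-en-1-yl)chroman-4-one | C=CC(C)(C)c1ccc(O)c([C@@H]2CC(=O)c3c(O)cc(O)c(CC=C(C)C)c3O2)c1 | target

**Step count**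

Total steps: 11. Longest linear sequence: 8 steps (steps 4 to 11, from 5-bromo-2-hydroxybenzaldehyde).

**Steps most likely to fail**

Step 9. A loose ion pair may give poor facial selectivity at C2. The acid may be consumed by protonation of the ynol ether. Methanol may capture the vinyl cation before ring A does. The allylic C2–O1 bond of 15 may re-ionise under acid and erode the enantiomeric purity. The fallback uses known chemistry, sets C2 by an aldol reaction and closes ring C by anionic acylation; it sets out from 11 and 5 and returns at 16. Acetal 11 is hydrolysed (PPTS, wet acetone) to 5-(2-methylbut-3-en-2-yl)-2-(triisopropylsilyloxy)benzaldehyde F1. A catalytic asymmetric Mukaiyama acetate aldol (SiCl4, a chiral bisphosphoramide Lewis base whose antipode is chosen for the 3R alcohol, 1-(tert-butyldimethylsilyloxy)-1-methoxyethene, CH2Cl2, –78 °C) should give methyl (3R)-3-hydroxy-3-[5-(2-methylbut-3-en-2-yl)-2-(triisopropylsilyloxy)phenyl]propanoate F2. Phenol 5 is brominated ortho to the hydroxyl (NBS, cat. i-Pr2NH, CH2Cl2) to 2-allyl-6-bromo-3,5-bis(tert-butyldimethylsilyloxy)phenol F3. Mitsunobu etherification of F3 with F2 (PPh3, DIAD, toluene, 0 °C) should proceed with inversion to methyl (3S)-3-[2-allyl-6-bromo-3,5-bis(tert-butyldimethylsilyloxy)phenoxy]-3-[5-(2-methylbut-3-en-2-yl)-2-(triisopropylsilyloxy)phenyl]propanoate F4. Bromine–lithium exchange (n-BuLi, THF, –100 °C) and attack of the aryllithium on the ester (Parham cyclisation) then close ring C and return to 16.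

Step 8. The ionising chloro ether may alkylate the electron-rich ring of 5 at carbon instead of oxygen, and the mixed acetal may hydrolyse or disproportionate during isolation. The fallback replaces the transient chloro ether by a storable sulfone donor; it sets out from 11 and 5 and returns at 13. Exchange of one methoxy group of 11 for benzenesulfinate (PhSO2H, CaCl2, CH2Cl2) should give the crystalline {2-[methoxy(phenylsulfonyl)methyl]-4-(2-methylbut-3-en-2-yl)phenoxy}triisopropylsilane F5. Substitution of the sulfinate by phenol 5 under mild buffered Lewis-acid activation (MgBr2·OEt2, NaHCO3, THF) then gives 13.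

Step 10. Metathesis may also occur at the ring B vinyl group, or turnover may stall at the allyl group flanked by two ortho oxygens. The fallback moves the metathesis to a stage with only one alkene; it sets out from 5 and returns at 18. Cross-metathesis of 5 with 17 under the conditions of step 10 should give 3,5-bis(tert-butyldimethylsilyloxy)-2-(3-methylbut-2-en-1-yl)phenol F6. Alkylation of F6 with chloro ether 12, made from 11 as in step 8, gives {2-[(3,5-bis(tert-butyldimethylsilyloxy)-2-(3-methylbut-2-en-1-yl)phenoxy)(methoxy)methyl]-4-(2-methylbut-3-en-2-yl)phenoxy}triisopropylsilane F7. The annulation of step 9 then gives, through (2S)-5,7-bis(tert-butyldimethylsilyloxy)-4-ethoxy-2-[5-(2-methylbut-3-en-2-yl)-2-(triisopropylsilyloxy)phenyl]-8-(3-methylbut-2-en-1-yl)-2H-chromene F8 and its hydrolysis in the flask, ketone 18 directly. This shifts the risk to ene-type capture of the oxocarbenium ion by the prenyl group, which is why it is held in reserve.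

Further compounds

F1 | step 9 | 5-(2-methylbut-3-en-2-yl)-2-(triisopropylsilyloxy)benzaldehyde | C=CC(C)(C)c1ccc(O[Si](C(C)C)(C(C)C)C(C)C)c(C=O)c1
F2 | step 9 | methyl (3R)-3-hydroxy-3-[5-(2-methylbut-3-en-2-yl)-2-(triisopropylsilyloxy)phenyl]propanoate | C=CC(C)(C)c1ccc(O[Si](C(C)C)(C(C)C)C(C)C)c([C@H](O)CC(=O)OC)c1
F3 | step 9 | 2-allyl-6-bromo-3,5-bis(tert-butyldimethylsilyloxy)phenol | C=CCc1c(O)c(Br)c(O[Si](C)(C)C(C)(C)C)cc1O[Si](C)(C)C(C)(C)C
F4 | step 9 | methyl (3S)-3-[2-allyl-6-bromo-3,5-bis(tert-butyldimethylsilyloxy)phenoxy]-3-[5-(2-methylbut-3-en-2-yl)-2-(triisopropylsilyloxy)phenyl]propanoate | C=CC(C)(C)c1ccc(O[Si](C(C)C)(C(C)C)C(C)C)c([C@@H](Oc2c(Br)c(O[Si](C)(C)C(C)(C)C)cc(O[Si](C)(C)C(C)(C)C)c2CC=C)CC(=O)OC)c1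
F5 | step 8 | {2-[methoxy(phenylsulfonyl)methyl]-4-(2-methylbut-3-en-2-yl)phenoxy}triisopropylsilane | COC(c1cc(C(C)(C)C=C)ccc1O[Si](C(C)C)(C(C)C)C(C)C)S(=O)(=O)c1ccccc1
F6 | step 10 | 3,5-bis(tert-butyldimethylsilyloxy)-2-(3-methylbut-2-en-1-yl)phenol | CC(C)=CCc1c(O)cc(O[Si](C)(C)C(C)(C)C)cc1O[Si](C)(C)C(C)(C)C
F7 | step 10 | {2-[(3,5-bis(tert-butyldimethylsilyloxy)-2-(3-methylbut-2-en-1-yl)phenoxy)(methoxy)methyl]-4-(2-methylbut-3-en-2-yl)phenoxy}triisopropylsilane | COC(Oc1cc(O[Si](C)(C)C(C)(C)C)cc(O[Si](C)(C)C(C)(C)C)c1CC=C(C)C)c1cc(C(C)(C)C=C)ccc1O[Si](C(C)C)(C(C)C)C(C)C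
F8 | step 10 | (2S)-5,7-bis(tert-butyldimethylsilyloxy)-4-ethoxy-2-[5-(2-methylbut-3-en-2-yl)-2-(triisopropylsilyloxy)phenyl]-8-(3-methylbut-2-en-1-yl)-2H-chromene | C=CC(C)(C)c1ccc(O[Si](C(C)C)(C(C)C)C(C)C)c([C@@H]2C=C(OCC)c3c(O[Si](C)(C)C(C)(C)C)cc(O[Si](C)(C)C(C)(C)C)c(CC=C(C)C)c3O2)c1
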